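## The problem

The target 18 is a fully substituted phloroglucinol. In benzofuran numbering its benzene ring carries a fused (2R)-2-(prop-1-en-2-yl)-2,3-dihydrofuran (O1 on C7a, the CH2 on C3a), hydroxyls on C4 and C6, a 2-methylpropanoyl group on C5 between them, and on C7 a single methylene carbon that ends at C3' of a 6'-ethyl-4'-hydroxy-5'-methyl-2'-pyranone (O1', C2' to C6').

Three oxygens of one phloroglucinol must take three different roles: the ether O1 is para to the ketone, while O4 and O6 are ortho to it and chelated. Telling the para oxygen from the ortho oxygens is therefore the first regiochemical task.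

The methylene bridge joins two carbon nucleophiles, C7 and C3'. Both react with formaldehyde, so a one-carbon electrophile offered to both at once also gives the two symmetrical dimers and O-alkylated pyranone.

C2 is the only stereocenter. It has no neighbour to relay from and nothing to control, so it must be set by a catalyst and then only preserved.

Several groups rule out rough treatment:
- The 1,1-disubstituted alkene excludes hydrogenolysis, protic acid and strong Lewis acids.
- The C2–O1 bond is an allylic aryl ether whose phenoxide is para to a ketone. Acid or zerovalent palladium can ionise it, which would open the ring or racemise C2.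
- The acylphloroglucinol and the acidic 4-hydroxy-2-pyranone do not tolerate strong base in air.

The enabling feature is that the bridge carbon on C7 sits directly beside the C6 hydroxyl, and the pyranone carbonyl C2' is only two atoms away from that bridge. O6, C2', C3', the CH2, C7 and C6 can therefore be closed into a six-membered aryl lactone (a dihydrocoumarin). This lactone holds the bridge on both partners before the pyranone exists and hands C2' to O1' when the pyranone ring is built.

## Retrosynthesis

**18 from 17.** The last operation only frees O4 from a tert-butyldimethylsilyl group. No skeletal bond is cut. The silyl ether is chosen because buffered fluoride removes it without touching the alkene, the allylic aryl ether or the pyranone, and because the same group is what makes the acid chloride 12 accessible.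

**17 from 12 and 14 (key disconnection).** The pyranone is cut at C4'–C5' and O1'–C2'.
- Against its neighbours: cutting at C7–CH2 or CH2–C3' would mean coupling a finished pyranone with ketone 6 through a formaldehyde equivalent, which brings back dimers and O-alkylation. Cutting inside the pyranone leaves the bridge bonded on both sides from the start.
- Within the pyranone, this cut gives a malonyl unit (C2'–C3'–C4') and a ketone unit (C5', C6', O1'), the pattern of malonyl chloride cyclocondensations. The second carboxyl of the malonyl unit is stored on O6 as the lactone of 12.
- Simplification: 12 lacks the whole heterocycle, and 14 is a five-carbon silyl enol ether.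
- Forward demands: the chloride end must acylate 14 at carbon first, and the aryl lactone must then acylate the new enol at oxygen. No stereochemistry is created.

**14 from 13.** The Si–O bond is cut. Pentan-3-one is symmetrical, so its enol ether has no regiochemical issue, and its geometry is lost in the pyranone.

**12 from 11 from 10.** These are functional-group changes on the lactone acid 10. One silyl reagent masks the last free phenol (O4) and turns the acid into a silyl ester. The silyl ester is the one carboxyl derivative that oxalyl chloride converts to the chloride without releasing hydrogen chloride, which the isopropenyl group would not tolerate.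

**10 from 6, 7 and formaldehyde.** The bonds C7–CH2, CH2–C3' and O6–C2' are cut. Formaldehyde does appear here, but its partner is Meldrum's acid 7. This condenses with formaldehyde far faster than the phenol does and is turned into methylene compound 8, which is only an electrophile. Ketone 6 then has a single nucleophilic carbon (C7) and a single hydroxyl next to it (O6; the other neighbour is the ether O1), so both bond formations are regiochemically fixed. The precursor 6 is the bare dihydrobenzofuran core.

**6 from 4 and 5.** The dihydrofuran is cut at C3–C3a and O1–C2, which leads to the ortho-iodophenol 4 and isoprene. A palladium-catalysed heteroannulation forms both bonds, the stereocenter and the isopropenyl group in one step. The classical sequence of prenylation, asymmetric epoxidation, cyclisation and dehydration needs four steps. The forward reaction must add the aryl group to the unsubstituted end of isoprene, close through the oxygen para to the ketone, and set C2 as R under ligand control.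

**4 from 3 from 1 and 2.** Iodination and Friedel–Crafts acylation are cut. The two open ring positions of 3 are equivalent, and phloroglucinol 1 is symmetrical, so neither step has a regiochemical choice.

## Roads not taken

**Alternative 1:** The benzene ring would be assembled by a Danheiser benzannulation, cutting C7a–C7 and C6–C5. Heating the cyclobutenone A1 with the siloxyalkyne A2 would give phenol A3 through a vinylketene, a [2+2] addition, a four-electron ring opening and a six-electron closure.
- Merits: A3 has three differentiated oxygens (free hydroxyl as the future O1, silyl ether as O6, ethyl ether as O4), the prenyl group on the future C3a and a methoxymethyl group on the future C7. The ortho/para oxygen question never arises.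
- Weak points: A1 and A2 each need several steps. The stereocenter must still be made from the prenyl group by asymmetric epoxidation, cyclisation and dehydration of a tertiary alcohol. The ketone must be introduced at C5 between two ethers. The ethyl ether on O4 needs a Lewis acid for cleavage that threatens the isopropenyl group and the allylic aryl ether. The benzylic methyl ether must finally be ionised to meet a pyranone, which reopens C- versus O-alkylation and dimer formation.
- Comparison: on oxygen differentiation this road is better than the chosen plan, which relies on an acidity difference in step 3. The chosen plan sets against it a route of about half the length, a bridge that is never a free electrophile, and no ether cleavage.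

**Alternative 2:** A Catellani annulation would cut C3–C3a and O1–C7a. Under palladium and norbornene the aryl iodide A4 would be alkylated at its free ortho C–H by the CH2 end of the enantiopure epoxide A5, and the alkoxide would then couple at the iodine-bearing carbon to give dihydrobenzofuran A6.
- Merits: the configuration at C2 comes from A5 and needs no asymmetric catalysis. The position of iodine fixes which oxygen becomes O1. The C7 carbon is already in place.
- Weak points: A4 is a multistep, fully protected arene. After the key step four tasks remain: acylation at C5 between two methoxymethyl ethers (most plausibly by lithiation), dehydration of the tertiary alcohol to the isopropenyl group, acidic removal of the methoxymethyl groups next to an acid-sensitive allylic aryl ether, and conversion of the silyloxymethyl group into the bridge to a pyranone, with the selectivity problems named above.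
- Comparison: this road is more certain than step 3 of the chosen plan in both regiochemistry and configuration of the dihydrofuran. The chosen plan answers with one operation that delivers the isopropenyl group directly, no acidic deprotection, and a lactone tether that settles the bridge.

**Alternative 3:** The benzene ring would be closed in polyketide fashion, cutting C4–C5. Methoxide would make the dioxo ester A7 attack its own ester carbon and aromatise to ketone A8, which is the same compound as 6.
- Merits: the acyl group ends para to O1 by construction, no halogen or palladium is needed, and everything after 6 would stay as planned.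
- Weak points: A7 needs an enantioselective dihydrofuran synthesis and dianion chemistry for the side chain. Under methoxide the C3 protons of the vinylogous carbonate are acidic, and β-elimination of O1 from C2 would open the ring and destroy the stereocenter. Triketo esters of this kind can also close by aldol reaction or by lactonisation to a pyranone instead of the wanted Claisen mode.
- Comparison: the endpoint is identical, and this road removes the ortho/para question of step 3. It replaces it with a question of cyclisation mode and configurational stability, and it is several steps longer. The chosen plan reaches 6 in three steps from phloroglucinol.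

Key step: step 8

## Route

Assumption: the enantiomeric series of the ligand TY-Phos is the one that converts 3-bromo-4-hydroxyacetophenone and isoprene into (R)-tremetone; the sense of induction is assumed to carry over to iodide 4, whose C2 substituents have the same priorities.

Step 1
Reactants: 1 benzene-1,3,5-triol (phloroglucinol); 2 2-methylpropanoyl chloride
Product: 3 2-methyl-1-(2,4,6-trihydroxyphenyl)propan-1-one
Conditions: AlCl3 (4 equiv), PhNO2–CH2Cl2, 0 °C → rt; ice/aq. HCl
Reagents that add atoms: none
Why: Friedel–Crafts C-acylation of phloroglucinol; the first acyl group deactivates the ring and binds aluminium, so the reaction should stop at the mono-ketone.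

Step 2
Reactants: 3 2-methyl-1-(2,4,6-trihydroxyphenyl)propan-1-one
Product: 4 1-(2,4,6-trihydroxy-3-iodophenyl)-2-methylpropan-1-one
Conditions: NIS (1.0 equiv), MeCN, −20 → 0 °C, dark
Reagents that add atoms: N-iodosuccinimide, O=C1CCC(=O)N1I
Why: Electrophilic aromatic iodination; the two open ring positions of 3 are equivalent, so only one regioisomer is possible, and one equivalent of reagent at low temperature should limit a second iodination.

Step 3
Reactants: 4 1-(2,4,6-trihydroxy-3-iodophenyl)-2-methylpropan-1-one; 5 2-methylbuta-1,3-diene (isoprene)
Product: 6 1-[(2R)-4,6-dihydroxy-2-(prop-1-en-2-yl)-2,3-dihydro-1-benzofuran-5-yl]-2-methylpropan-1-one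
Conditions: 5 (3 equiv), Pd2(dba)3·CHCl3 (5 mol %), TY-Phos (chiral sulfinamide monophosphine, 12 mol %), NaOPh (2 equiv), THF–toluene, 60 °C, sealed tube; pH 5 buffer
Reagents that add atoms: none
Why: Enantioselective palladium-catalysed heteroannulation of an ortho-halophenol with a 1,3-diene (Heck insertion followed by Tsuji–Trost etherification): the arylpalladium species adds to the unsubstituted terminus of isoprene (bond C3–C3a) and the π-allyl complex is closed by a phenoxide at the internal carbon (bond O1–C2), which leaves the isopropenyl group. The chiral ligand should set C2 as R in the C–O bond-forming step, as in the tremetone series. The closing oxygen is expected to be the one para to the ketone, because it is the most acidic, non-chelated hydroxyl and the one ionised by phenoxide, in line with the usual alkylation of such triols at that oxygen under mild base.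

Step 4
Reactants: 6 1-[(2R)-4,6-dihydroxy-2-(prop-1-en-2-yl)-2,3-dihydro-1-benzofuran-5-yl]-2-methylpropan-1-one; 7 2,2-dimethyl-1,3-dioxane-4,6-dione (Meldrum's acid)
Product: 10 (2R)-lactone acid (2-oxochroman-3-carboxylic acid ring closed between O6 and C7 of 6; both epimers at the carboxyl-bearing carbon), via methylene Meldrum's acid 8 (not isolated), via Meldrum's acid Michael adduct 9 (not isolated)
Conditions: 7 (1.1 equiv), aq. CH2O (1.05 equiv), L-proline (10 mol %), MeCN, rt, 20 min; then 6, rt → 45 °C; pH 3 buffer
Reagents that add atoms: formaldehyde, C=O
Why: Knoevenagel condensation of 7 with formaldehyde gives 8 before 6 is added; Michael addition of C7, the only free ring carbon, gives 9, and the neighbouring C6 hydroxyl opens the dioxanedione with loss of acetone (lactonisation), as in the known three-component condensations of phenols, aldehydes and Meldrum's acid. Only O6 can close because the other neighbour of C7 is the ether oxygen; the temperature is kept below that of malonic-type decarboxylation, and the new carbon forms as both epimers, which is of no consequence.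

Step 5
Reactants: 10 (2R)-lactone acid
Product: 11 bis-silyl derivative of 10 (tert-butyldimethylsilyl ether at O4 and tert-butyldimethylsilyl ester)
Conditions: TBSOTf (2.2 equiv), 2,6-lutidine (3 equiv), CH2Cl2, −40 → 0 °C; pentane, filtration, evaporation (no water)
Reagents that add atoms: tert-butyldimethylsilyl trifluoromethanesulfonate, CC(C)(C)[Si](C)(C)OS(=O)(=O)C(F)(F)F
Why: Silylation of a phenol and a carboxylic acid with a silyl triflate and a hindered pyridine; the triflate is reactive enough for the ketone-chelated C4 hydroxyl, and the non-nucleophilic base should leave the aryl lactone closed.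

Step 6
Reactants: 11 bis-silyl derivative of 10
Product: 12 acid chloride (2-oxochroman-3-carbonyl chloride fused at O6 and C7; O4 as tert-butyldimethylsilyl ether; 2R; epimers at the lactone carbon)
Conditions: (COCl)2 (1.2 equiv), DMF (cat.), CH2Cl2, 0 °C → rt; evaporation, used at once
Reagents that add atoms: oxalyl chloride, ClC(=O)C(Cl)=O
Why: Conversion of a tert-butyldimethylsilyl ester into the acid chloride by oxalyl chloride and catalytic DMF (Vilsmeier-type chloride transfer); the silyl group leaves as the silyl chloride, so no hydrogen chloride meets the isopropenyl group or the aryl silyl ether.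

Step 7
Reactants: 13 pentan-3-one
Product: 14 (Z)-trimethyl(pent-2-en-3-yloxy)silane
Conditions: TMSOTf (1.1 equiv), Et3N (1.3 equiv), Et2O, 0 °C → rt; distillation
Reagents that add atoms: trimethylsilyl trifluoromethanesulfonate, C[Si](C)(C)OS(=O)(=O)C(F)(F)F
Why: Soft enolisation and O-silylation of a symmetrical ketone; the (Z)-isomer should predominate, and the geometry is irrelevant because both alkene carbons end in the pyranone ring.

Step 8
Reactants: 12 acid chloride; 14 (Z)-trimethyl(pent-2-en-3-yloxy)silane
Product: 17 4-O-tert-butyldimethylsilyl ether of the target (3-{[(2R)-4-(tert-butyldimethylsilyloxy)-6-hydroxy-5-(2-methylpropanoyl)-2-(prop-1-en-2-yl)-2,3-dihydro-1-benzofuran-7-yl]methyl}-6-ethyl-4-hydroxy-5-methyl-2H-pyran-2-one), via acylketene 15 (not isolated), via diketone lactone 16 (not isolated)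
Conditions: 14 (3 equiv), Et3N (1.1 equiv, slow addition), CH2Cl2, −78 → 0 °C; then DBU (2.5 equiv), 0 °C → rt; pH 5 phosphate buffer
Reagents that add atoms: none
Why: Proposed new method: triethylamine should dehydrochlorinate the malonyl-type chloride 12 to acylketene 15, whose ketene carbon is attacked by the nucleophilic carbon of 14 (bond C4'–C5') to give, after silyl transfer, the 2-methyl-1,3-diketone 16 that still holds the aryl lactone; a [2+2] or [4+2] adduct of 15 and 14 would be a donor–acceptor system that should open to the same intermediate under base. DBU then enolises the ethyl ketone, and the enol oxygen adds to the lactone carbonyl in a 6-exo-trig acyl transfer (bond O1'–C2') that expels the C6 phenoxide and closes the one new ring, the 4-hydroxy-2-pyranone. The closest known reaction types are the cyclocondensation of silyl enol ethers with malonyl dichlorides and of enols with aryl malonates to 4-hydroxy-2-pyranones, and the base-induced lactonisation of 3,5-dioxo esters; what is new is that the second acyl donor is a dihydrocoumarin lactone in the same molecule. No stereocenter is formed: the lactone epimers converge because that carbon becomes sp2, and C2 is remote from every bond change. The step needs chemoselectivity between two acyl groups and between C- and O-acylation; the chloride, as the ketene, is by far the stronger electrophile and reacts first at carbon, while the aryl ester reacts second and only intramolecularly at oxygen. The transfer should be driven forward by formation of the acidic pyranone and of a ketone-chelated phenol. The silyl ether keeps O4 out of play, and its partial loss here would be harmless because the next step removes it.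

Step 9
Reactants: 17 4-O-tert-butyldimethylsilyl ether of the target
Product: 18 3-{[(2R)-4,6-dihydroxy-5-(2-methylpropanoyl)-2-(prop-1-en-2-yl)-2,3-dihydro-1-benzofuran-7-yl]methyl}-6-ethyl-4-hydroxy-5-methyl-2H-pyran-2-one (target)
Conditions: Bu4NF (1.2 equiv), AcOH (1.5 equiv), THF, 0 °C
Reagents that add atoms: none
Why: Fluoride-mediated cleavage of an aryl silyl ether activated by the ortho ketone; acetic acid buffers the phenoxide and the acidic pyranone, so the acylphloroglucinol and the allylic aryl ether at C2 are not exposed to free base.

## Compound list

1 | benzene-1,3,5-triol (phloroglucinol) | Oc1cc(O)cc(O)c1 | starting material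
2 | 2-methylpropanoyl chloride | CC(C)C(Cl)=O | starting material
3 | 2-methyl-1-(2,4,6-trihydroxyphenyl)propan-1-one | CC(C)C(=O)c1c(O)cc(O)cc1O | intermediate
4 | 1-(2,4,6-trihydroxy-3-iodophenyl)-2-methylpropan-1-one | CC(C)C(=O)c1c(O)cc(O)c(I)c1O | intermediate
5 | 2-methylbuta-1,3-diene (isoprene) | C=CC(C)=C | starting material
6 | 1-[(2R)-4,6-dihydroxy-2-(prop-1-en-2-yl)-2,3-dihydro-1-benzofuran-5-yl]-2-methylpropan-1-one | C=C(C)[C@H]1Cc2c(O)c(C(=O)C(C)C)c(O)cc2O1 | intermediate
7 | 2,2-dimethyl-1,3-dioxane-4,6-dione (Meldrum's acid) | CC1(C)OC(=O)CC(=O)O1 | starting material
8 | 2,2-dimethyl-5-methylidene-1,3-dioxane-4,6-dione (methylene Meldrum's acid) | C=C1C(=O)OC(C)(C)OC1=O | intermediate (not isolated)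
9 | 5-{[(2R)-4,6-dihydroxy-5-(2-methylpropanoyl)-2-(prop-1-en-2-yl)-2,3-dihydro-1-benzofuran-7-yl]methyl}-2,2-dimethyl-1,3-dioxane-4,6-dione | C=C(C)[C@H]1Cc2c(O)c(C(=O)C(C)C)c(O)c(CC3C(=O)OC(C)(C)OC3=O)c2O1 | intermediate (not isolated)
10 | (2R)-lactone acid: dihydrobenzofuran 6 in which O6 and C7 are joined as O6–C(=O)–CH(CO2H)–CH2–C7 (a 2-oxochroman-3-carboxylic acid), with 4-OH, 5-(2-methylpropanoyl) and 2-(prop-1-en-2-yl) retained; both epimers at the carboxyl-bearing carbon | C=C(C)[C@H]1Cc2c(O)c(C(=O)C(C)C)c3OC(=O)C(C(=O)O)Cc3c2O1 | intermediate
11 | bis-silyl derivative of 10: tert-butyldimethylsilyl ether at O4 and tert-butyldimethylsilyl ester of the carboxyl group; 2R; both epimers at the lactone carbon | C=C(C)[C@H]1Cc2c(O[Si](C)(C)C(C)(C)C)c(C(=O)C(C)C)c3OC(=O)C(C(=O)O[Si](C)(C)C(C)(C)C)Cc3c2O1 | intermediate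
12 | acid chloride: 2-oxochroman-3-carbonyl chloride fused at O6 and C7 of the (2R)-dihydrobenzofuran ketone, O4 as tert-butyldimethylsilyl ether; both epimers at the lactone carbon | C=C(C)[C@H]1Cc2c(O[Si](C)(C)C(C)(C)C)c(C(=O)C(C)C)c3OC(=O)C(C(Cl)=O)Cc3c2O1 | intermediate
13 | pentan-3-one | CCC(=O)CC | starting material
14 | (Z)-trimethyl(pent-2-en-3-yloxy)silane | C/C=C(\O[Si](C)(C)C)CC | intermediate
15 | acylketene from 12: the lactone carbon carries an exocyclic C=C=O (3-(oxomethylidene)-2-oxochroman), O4 silyl ether, 2R | C=C(C)[C@H]1Cc2c(O[Si](C)(C)C(C)(C)C)c(C(=O)C(C)C)c3OC(=O)C(=C=O)Cc3c2O1 | intermediate (not isolated)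
16 | diketone lactone: the lactone carbon of 12 bears a 2-methyl-3-oxopentanoyl group in place of the chlorocarbonyl group; drawn as the triketo form, present in the flask partly as its trimethylsilyl enol ether; 2R, other centers as mixtures | C=C(C)[C@H]1Cc2c(O[Si](C)(C)C(C)(C)C)c(C(=O)C(C)C)c3OC(=O)C(C(=O)C(C)C(=O)CC)Cc3c2O1 | intermediate (not isolated)
17 | 3-{[(2R)-4-(tert-butyldimethylsilyloxy)-6-hydroxy-5-(2-methylpropanoyl)-2-(prop-1-en-2-yl)-2,3-dihydro-1-benzofuran-7-yl]methyl}-6-ethyl-4-hydroxy-5-methyl-2H-pyran-2-one | C=C(C)[C@H]1Cc2c(O[Si](C)(C)C(C)(C)C)c(C(=O)C(C)C)c(O)c(Cc3c(O)c(C)c(CC)oc3=O)c2O1 | intermediate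
18 | 3-{[(2R)-4,6-dihydroxy-5-(2-methylpropanoyl)-2-(prop-1-en-2-yl)-2,3-dihydro-1-benzofuran-7-yl]methyl}-6-ethyl-4-hydroxy-5-methyl-2H-pyran-2-one | C=C(C)[C@H]1Cc2c(O)c(C(=O)C(C)C)c(O)c(Cc3c(O)c(C)c(CC)oc3=O)c2O1 | target

## Step count and risk

Total steps: 9. Longest linear sequence: 8 (steps 1 to 6, 8 and 9, from phloroglucinol 1). Step 7 is a one-step side branch.

**Step 8 (key step, proposed new method).**
- What may go wrong: the ketene may be consumed by dimerisation, or by cycloaddition across the lactone carbonyl that does not reopen. The acyl transfer may also stall at the open diketone stage, because an aryl lactone has not been used before as the second acyl donor of a pyranone cyclocondensation.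
- Fallback (known chemistry): it sets out from 14, draws on 6, and rejoins the route at 18. Enol ether 14 and malonyl dichloride in ether should give 6-ethyl-4-hydroxy-5-methyl-2H-pyran-2-one F1 by the established silyl enol ether–malonyl chloride condensation. A Mannich reaction of F1 with dimethylmethylideneammonium iodide should give 3-[(dimethylamino)methyl]-6-ethyl-4-hydroxy-5-methyl-2H-pyran-2-one F2. Heating F2 with ketone 6 in dioxane should release dimethylamine and 6-ethyl-5-methyl-3-methylidenepyran-2,4-dione F3, which the free C7 of 6 captures to give 18 directly. This is the classical Mannich-base route to methylene-bridged pyranone–acylphloroglucinols. It accepts the dimer problem that the lactone tether was meant to avoid.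

**Step 3.**
- What may go wrong: partial ring closure through a chelated ortho oxygen instead of the para oxygen; loss of enantiomeric purity by re-ionisation of the allylic aryl ether with zerovalent palladium; slow turnover with a polyphenoxide substrate.
- Fallback: it sets out from 3 and rejoins at 6, leaving only one hydroxyl free next to iodine.
  - Benzyl bromide and K2CO3 should give the para ether 1-[4-(benzyloxy)-2,6-dihydroxyphenyl]-2-methylpropan-1-one F4.
  - TBSOTf and 2,6-lutidine should give the bis-silyl ether 1-[4-(benzyloxy)-2,6-bis(tert-butyldimethylsilyloxy)phenyl]-2-methylpropan-1-one F5.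
  - Hydrogenolysis over Pd/C, before any alkene is present, should give 1-[2,6-bis(tert-butyldimethylsilyloxy)-4-hydroxyphenyl]-2-methylpropan-1-one F6.
  - NIS should give 1-[2,6-bis(tert-butyldimethylsilyloxy)-4-hydroxy-3-iodophenyl]-2-methylpropan-1-one F7.
  - The heteroannulation of step 3 should then give 1-[(2R)-4,6-bis(tert-butyldimethylsilyloxy)-2-(prop-1-en-2-yl)-2,3-dihydro-1-benzofuran-5-yl]-2-methylpropan-1-one F8.
  - Bu4NF with acetic acid should return 6.

**Step 4.**
- What may go wrong: formaldehyde may bridge two molecules of 6; the methylene compound 8 may polymerise before C7 attacks; the malonic half ester may decarboxylate on warming.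
- Fallback: it sets out from 6 and rejoins at 10, separating the two carbon–carbon bond formations. A Mannich reaction of 6 with dimethylmethylideneammonium iodide should give 1-[(2R)-7-[(dimethylamino)methyl]-4,6-dihydroxy-2-(prop-1-en-2-yl)-2,3-dihydro-1-benzofuran-5-yl]-2-methylpropan-1-one F9. Warming F9 with Meldrum's acid 7 in acetonitrile should expel dimethylamine to give the ortho-quinone methide F10. Conjugate addition of 7 should then give adduct 9, which lactonises to 10 as in step 4.

**Step 5.**
- What may go wrong: incomplete silylation of the chelated, hindered C4 hydroxyl; opening of the aryl lactone; hydrolysis of the silyl ester on handling, after which step 6 would release hydrogen chloride.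
- Fallback: it sets out from 10 and rejoins at 18 without any silyl group. 1-Chloro-N,N,2-trimethylprop-1-en-1-amine should convert 10 under neutral conditions into the acid chloride with free C4 hydroxyl F11, relying on the poor nucleophilicity of the chelated phenol. Under the conditions of step 8, F11 should pass through the unprotected acylketene F12 and the unprotected diketone lactone F13 to give 18 directly.

## Further compounds

F1 | step 8 | 6-ethyl-4-hydroxy-5-methyl-2H-pyran-2-one | CCc1oc(=O)cc(O)c1C
F2 | step 8 | 3-[(dimethylamino)methyl]-6-ethyl-4-hydroxy-5-methyl-2H-pyran-2-one | CCc1oc(=O)c(CN(C)C)c(O)c1C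
F3 | step 8 | 6-ethyl-5-methyl-3-methylidenepyran-2,4-dione | C=C1C(=O)OC(CC)=C(C)C1=O
F4 | step 3 | 1-[4-(benzyloxy)-2,6-dihydroxyphenyl]-2-methylpropan-1-one | CC(C)C(=O)c1c(O)cc(OCc2ccccc2)cc1O
F5 | step 3 | 1-[4-(benzyloxy)-2,6-bis(tert-butyldimethylsilyloxy)phenyl]-2-methylpropan-1-one | CC(C)C(=O)c1c(O[Si](C)(C)C(C)(C)C)cc(OCc2ccccc2)cc1O[Si](C)(C)C(C)(C)C
F6 | step 3 | 1-[2,6-bis(tert-butyldimethylsilyloxy)-4-hydroxyphenyl]-2-methylpropan-1-one | CC(C)C(=O)c1c(O[Si](C)(C)C(C)(C)C)cc(O)cc1O[Si](C)(C)C(C)(C)C
F7 | step 3 | 1-[2,6-bis(tert-butyldimethylsilyloxy)-4-hydroxy-3-iodophenyl]-2-methylpropan-1-one | CC(C)C(=O)c1c(O[Si](C)(C)C(C)(C)C)cc(O)c(I)c1O[Si](C)(C)C(C)(C)C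
F8 | step 3 | 1-[(2R)-4,6-bis(tert-butyldimethylsilyloxy)-2-(prop-1-en-2-yl)-2,3-dihydro-1-benzofuran-5-yl]-2-methylpropan-1-one | C=C(C)[C@H]1Cc2c(O[Si](C)(C)C(C)(C)C)c(C(=O)C(C)C)c(O[Si](C)(C)C(C)(C)C)cc2O1
F9 | step 4 | 1-[(2R)-7-[(dimethylamino)methyl]-4,6-dihydroxy-2-(prop-1-en-2-yl)-2,3-dihydro-1-benzofuran-5-yl]-2-methylpropan-1-one | C=C(C)[C@H]1Cc2c(O)c(C(=O)C(C)C)c(O)c(CN(C)C)c2O1
F10 | step 4 | ortho-quinone methide of 6: (2R)-4-hydroxy-7-methylidene-5-(2-methylpropanoyl)-2-(prop-1-en-2-yl)-2,3-dihydro-1-benzofuran-6(7H)-one | C=C(C)[C@H]1CC2=C(O1)C(=C)C(=O)C(C(=O)C(C)C)=C2O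
F11 | step 5 | acid chloride of 10 with free C4 hydroxyl (2R; epimers at the lactone carbon) | C=C(C)[C@H]1Cc2c(O)c(C(=O)C(C)C)c3OC(=O)C(C(Cl)=O)Cc3c2O1
F12 | step 5 | acylketene from F11 (O4-unprotected counterpart of 15) | C=C(C)[C@H]1Cc2c(O)c(C(=O)C(C)C)c3OC(=O)C(=C=O)Cc3c2O1
F13 | step 5 | diketone lactone with free C4 hydroxyl (O4-unprotected counterpart of 16) | C=C(C)[C@H]1Cc2c(O)c(C(=O)C(C)C)c3OC(=O)C(C(=O)C(C)C(=O)CC)Cc3c2O1
A1 | alternative 1 | 3-ethoxy-4-(3-methylbut-2-en-1-yl)cyclobut-2-en-1-one | CCOC1=CC(=O)C1CC=C(C)C
A2 | alternative 1 | triisopropyl[(3-methoxyprop-1-yn-1-yl)oxy]silane | COCC#CO[Si](C(C)C)(C(C)C)C(C)C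
A3 | alternative 1 | 3-ethoxy-2-(3-methylbut-2-enyl)-6-(methoxymethyl)-5-(triisopropylsilyloxy)phenol | Oc1c(COC)c(O[Si](C(C)C)(C(C)C)C(C)C)cc(OCC)c1CC=C(C)C
A4 | alternative 2 | tert-butyl{[2-iodo-4,6-bis(methoxymethoxy)phenyl]methoxy}dimethylsilane | COCOc1cc(I)c(CO[Si](C)(C)C(C)(C)C)c(OCOC)c1
A5 | alternative 2 | (R)-triethyl{[2-(oxiran-2-yl)propan-2-yl]oxy}silane | CC(C)(O[Si](CC)(CC)CC)[C@H]1CO1
A6 | alternative 2 | (2R)-7-(tert-butyldimethylsilyloxymethyl)-4,6-bis(methoxymethoxy)-2-[2-(triethylsilyloxy)propan-2-yl]-2,3-dihydrobenzofuran | CC(C)(O[Si](CC)(CC)CC)[C@H]1Cc2c(OCOC)cc(OCOC)c(CO[Si](C)(C)C(C)(C)C)c2O1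
A7 | alternative 3 | methyl (5R)-2-(5-methyl-2,4-dioxohexyl)-5-(prop-1-en-2-yl)-4,5-dihydrofuran-3-carboxylate | C=C(C)[C@H]1CC(C(=O)OC)=C(CC(=O)CC(=O)C(C)C)O1
A8 | alternative 3 | 1-[(2R)-4,6-dihydroxy-2-(prop-1-en-2-yl)-2,3-dihydrobenzofuran-5-yl]-2-methylpropan-1-one (same compound as 6) | C=C(C)[C@H]1Cc2c(O)c(C(=O)C(C)C)c(O)cc2O1
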